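**Retrosynthetic overview**

1. The ring-fusion C–Br is put in last by radical hydrobromination of a ring alkene; that alkene comes from the enol triflate of a Birch-derived ketone, and the side-chain stereocentre on the cyclopentane comes from hydrogenation of an exocyclic alkene.
2. The cyclopentane and the γ-lactone are closed together by a gold-triggered carbolactonisation of a 1,6-enyne amide, which also releases the chiral auxiliary.
3. The enyne comes from acetylide addition of the core alkyne to the ring A ketone, (R)-4-bromo-3,3-dimethylcyclohexanone.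
4. The core cyclohexadiene with its quaternary carbon comes from a Schultz Birch reduction–alkylation of a 2-methoxy-5-methylbenzamide.
5. The ring A ketone comes from a Shi epoxide by bromide opening, lactonisation, methylenation and an O-to-C ring switch. Ring order: ring A (separate fragment), core six-membered ring from the arene, then cyclopentane and lactone in one operation.

Assumption: the Schultz Birch reduction–alkylation is taken to follow its chelated-enolate model (alkylation anti to the methoxymethyl arm), for which the (R)-auxiliary gives the quaternary carbon needed; if the sense is the opposite, (S)-2-(methoxymethyl)pyrrolidine is used and nothing else changes.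

Locants for the tricycle (11-oxatricyclo[4.3.2.0(1,5)]undecane): C1 quaternary ring-fusion carbon, C4 side-chain carbon, C5 ring-fusion CH, C6 C(Me)–O, C8/C9 ring CH2/CHBr, C10 lactone C=O, O11.

**Route**

Step 1
Reactants: 1 2-methylbut-3-en-2-ol; 2 triethyl orthoacetate
Product: 3 ethyl 5-methylhex-4-enoate
Conditions: 2 (3 equiv), EtCO2H (cat.), 140 °C, EtOH distilled off
Reagents that add atoms: none
Why: Johnson–Claisen rearrangement; the mixed ketene acetal of the tertiary allylic alcohol undergoes a [3,3] shift to the γ,δ-unsaturated ester (no stereocentre).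

Step 2
Reactants: 3 ethyl 5-methylhex-4-enoate
Product: 4 ethyl 3-[(2S)-3,3-dimethyloxiran-2-yl]propanoate
Conditions: 1,2:4,5-di-O-isopropylidene-β-L-erythro-2,3-hexodiulo-2,6-pyranose (0.3 equiv, the enantiomer of the Shi ketone), KHSO5, K2CO3, Bu4NHSO4, MeCN–CH2(OMe)2–aq. Na2B4O7 buffer, 0 °C
Reagents that add atoms: potassium peroxymonosulfate, [K+].[O-]S(=O)(=O)OO
Why: Shi asymmetric epoxidation; the chiral dioxirane of the L-series ketone epoxidises the trisubstituted alkene through the spiro transition state to give the (S)-epoxide (the D-fructose ketone gives R).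

Step 3
Reactants: 4 ethyl 3-[(2S)-3,3-dimethyloxiran-2-yl]propanoate
Product: 6 (5R)-5-bromo-6,6-dimethyloxan-2-one, via bromohydrin ester 5 (not isolated)
Conditions: LiBr, AcOH, THF, 23 °C; then TsOH·H2O (cat.), toluene, 60 °C
Reagents that add atoms: lithium bromide, [Li+].[Br-]
Why: SN2 opening of the epoxide by bromide at the less substituted carbon with inversion sets the (R)-C–Br next to the tertiary carbinol, which then lactonises under acid catalysis.

Step 4
Reactants: 6 (5R)-5-bromo-6,6-dimethyloxan-2-one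
Product: 7 (3R)-3-bromo-2,2-dimethyl-6-methylideneoxane
Conditions: Cp2TiMe2 (2 equiv), toluene, 65 °C, dark
Reagents that add atoms: dimethyltitanocene, C[Ti](C)(C1C=CC=C1)C1C=CC=C1
Why: Petasis methylenation of the lactone carbonyl through Cp2Ti=CH2 gives the exocyclic enol ether; the C–Br centre is not touched.

Step 5
Reactants: 7 (3R)-3-bromo-2,2-dimethyl-6-methylideneoxane
Product: 8 (4R)-4-bromo-3,3-dimethylcyclohexan-1-one
Conditions: Me3SiOTf (0.2 equiv), 2,6-di-tert-butyl-4-methylpyridine (0.3 equiv), CH2Cl2, −78 to −20 °C; aq. NaHCO3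
Reagents that add atoms: none
Why: Proposed new method: a silyl-triflate-catalysed 1,3 O-to-C shift of the cyclic enol ether — silylation of the ring oxygen lets the tertiary C–O bond ionise with help from the neighbouring bromine to a bromonium ion and a silyl enol ether, whose CH2 terminus recloses on the tertiary carbon, the bridged bromonium keeping C4 configured; closest known reaction types are the Petasis–Ferrier rearrangement and the Reetz–Mukaiyama tert-alkylation of silyl enol ethers.

Step 6
Reactants: 9 2-methoxy-5-methylbenzoic acid; 10 (2R)-2-(methoxymethyl)pyrrolidine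
Product: 12 (2-methoxy-5-methylphenyl)[(2R)-2-(methoxymethyl)pyrrolidin-1-yl]methanone, via acid chloride 11 (not isolated)
Conditions: (COCl)2, DMF (cat.), CH2Cl2, 0 to 23 °C; then 10, Et3N, CH2Cl2, 0 °C
Reagents that add atoms: none
Why: N-acylation through the acid chloride; the auxiliary stereocentre is not involved.

Step 7
Reactants: 12 (2-methoxy-5-methylphenyl)[(2R)-2-(methoxymethyl)pyrrolidin-1-yl]methanone; 13 (4-bromobut-1-yn-1-yl)trimethylsilane
Product: 17 [(1S)-1-(but-3-yn-1-yl)-3-methyl-6-oxocyclohex-2-en-1-yl][(2R)-2-(methoxymethyl)pyrrolidin-1-yl]methanone, via potassium enolate 14 (not isolated), via silylalkyne enol ether 15 (not isolated), via alkyne enol ether 16 (not isolated)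
Conditions: K (2.2 equiv), NH3–THF, t-BuOH (1 equiv), −78 °C; penta-1,3-diene; 13, −78 to −33 °C; NH4Cl; then K2CO3 (cat.), MeOH, 23 °C; then 1 M HCl (cat.), MeOH–H2O, 0 °C
Reagents that add atoms: water, O
Why: Schultz asymmetric Birch reduction–alkylation: the benzamide is reduced to the chelated potassium enolate, which takes the alkyl bromide at C1 on the face anti to the methoxymethyl arm (1S quaternary carbon), after which methanolysis removes the alkynyl silyl group and dilute acid hydrolyses the enol ether to the ketone.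

Step 8
Reactants: 17 [(1S)-1-(but-3-yn-1-yl)-3-methyl-6-oxocyclohex-2-en-1-yl][(2R)-2-(methoxymethyl)pyrrolidin-1-yl]methanone
Product: 19 (6S)-6-(but-3-yn-1-yl)-6-{[(2R)-2-(methoxymethyl)pyrrolidin-1-yl]carbonyl}-4-methylcyclohexa-1,4-dien-1-yl trifluoromethanesulfonate, via potassium enolate 18 (not isolated)
Conditions: KN(SiMe3)2 (1.05 equiv), THF, −78 °C; PhNTf2, −78 to 0 °C
Reagents that add atoms: N-phenylbis(trifluoromethanesulfonimide), O=S(=O)(N(c1ccccc1)S(=O)(=O)C(F)(F)F)C(F)(F)F
Why: Enolate formation and O-triflation (enol triflate synthesis); the ketone can enolise only toward its CH2 neighbour because the other α-carbon is quaternary, and the ketone α-proton is removed before the alkyne C–H.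

Step 9
Reactants: 19 (6S)-6-(but-3-yn-1-yl)-6-{[(2R)-2-(methoxymethyl)pyrrolidin-1-yl]carbonyl}-4-methylcyclohexa-1,4-dien-1-yl trifluoromethanesulfonate; 8 (4R)-4-bromo-3,3-dimethylcyclohexan-1-one
Product: 21 (6S)-6-{4-[(1S,4R)-4-bromo-1-hydroxy-3,3-dimethylcyclohexyl]but-3-yn-1-yl}-6-{[(2R)-2-(methoxymethyl)pyrrolidin-1-yl]carbonyl}-4-methylcyclohexa-1,4-dien-1-yl trifluoromethanesulfonate, via lithium acetylide 20 (not isolated)
Conditions: LiN(i-Pr)2, THF, −78 °C; CeCl3; 8, −95 to −60 °C; aq. NH4Cl
Reagents that add atoms: none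
Why: 1,2-Addition of the cerium acetylide to the ketone: the nucleophile enters equatorially, anti to the axial 3-methyl group of the chair with equatorial bromine, giving the axial alcohol cis to bromine; because this rests on the modest equatorial preference of bromine, the selectivity is expected to be moderate and the minor epimer is removed by chromatography.

Step 10
Reactants: 21 (6S)-6-{4-[(1S,4R)-4-bromo-1-hydroxy-3,3-dimethylcyclohexyl]but-3-yn-1-yl}-6-{[(2R)-2-(methoxymethyl)pyrrolidin-1-yl]carbonyl}-4-methylcyclohexa-1,4-dien-1-yl trifluoromethanesulfonate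
Product: 23 (1S,4Z,5S,6S)-4-{[(1S,4R)-4-bromo-1-hydroxy-3,3-dimethylcyclohexyl]methylidene}-6-methyl-10-oxo-11-oxatricyclo[4.3.2.0(1,5)]undec-8-en-9-yl trifluoromethanesulfonate, via iminium ether 22 (not isolated)
Conditions: (Ph3P)AuNTf2 (5 mol %), AcOH (2 equiv), H2O (5 equiv), CH2Cl2, 23 °C; aq. NaHCO3
Reagents that add atoms: water, O
Why: Proposed new method: gold-catalysed 5-exo-dig carbolactonisation of the 1,6-enyne amide — the gold-activated alkyne, tethered to the quaternary carbon, is attacked by the trisubstituted ring alkene on the tether face (cis ring fusion C1/C5) while the amide oxygen traps the developing tertiary cation anti at C6, anti-carboauration and protodeauration give the (Z)-alkene, and water hydrolyses the iminium ether to the lactone with release of the auxiliary; closest known reaction types are Echavarren-type alkoxycyclisation of 1,6-enynes, Toste-type enyne polycyclisations ended by carboxylic acids and the Schultz iodolactonisation of these amides.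

Step 11
Reactants: 23 (1S,4Z,5S,6S)-4-{[(1S,4R)-4-bromo-1-hydroxy-3,3-dimethylcyclohexyl]methylidene}-6-methyl-10-oxo-11-oxatricyclo[4.3.2.0(1,5)]undec-8-en-9-yl trifluoromethanesulfonate
Product: 24 (1S,4R,5S,6S)-4-{[(1R,4R)-4-bromo-1-hydroxy-3,3-dimethylcyclohexyl]methyl}-6-methyl-10-oxo-11-oxatricyclo[4.3.2.0(1,5)]undec-8-en-9-yl trifluoromethanesulfonate
Conditions: H2 (1 atm), [Ir(cod)(PCy3)(py)]PF6 (5 mol %), CH2Cl2, 23 °C
Reagents that add atoms: none
Why: Homogeneous alkene hydrogenation: H2 adds to the exocyclic alkene from the open face of the cyclopentane, syn to H-5 and away from the quaternary C6, so the side chain ends cis to C6 (4R), while the hindered, electron-poor enol triflate is left alone.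

Step 12
Reactants: 24 (1S,4R,5S,6S)-4-{[(1R,4R)-4-bromo-1-hydroxy-3,3-dimethylcyclohexyl]methyl}-6-methyl-10-oxo-11-oxatricyclo[4.3.2.0(1,5)]undec-8-en-9-yl trifluoromethanesulfonate
Product: 25 (1R,4R,5S,6S)-4-{[(1R,4R)-4-bromo-1-hydroxy-3,3-dimethylcyclohexyl]methyl}-6-methyl-11-oxatricyclo[4.3.2.0(1,5)]undec-8-en-10-one
Conditions: Pd(OAc)2 (5 mol %), PPh3 (10 mol %), HCO2H, Bu3N, DMF, 60 °C
Reagents that add atoms: none
Why: Palladium-catalysed formate reduction of an enol triflate (Cacchi reduction): oxidative addition, formate exchange, loss of CO2 and reductive elimination replace OTf by H without touching the secondary alkyl bromide or the lactone.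

Step 13
Reactants: 25 (1R,4R,5S,6S)-4-{[(1R,4R)-4-bromo-1-hydroxy-3,3-dimethylcyclohexyl]methyl}-6-methyl-11-oxatricyclo[4.3.2.0(1,5)]undec-8-en-10-one
Product: 26 (1R,4R,5S,6S,9R)-9-bromo-4-{[(1R,4R)-4-bromo-1-hydroxy-3,3-dimethylcyclohexyl]methyl}-6-methyl-11-oxatricyclo[4.3.2.0(1,5)]undecan-10-one (CNP0282702.1)
Conditions: Co(acac)2 (0.25 equiv), t-BuOOH, Et3SiH, TsBr, n-PrOH, 23 °C
Reagents that add atoms: 4-methylbenzenesulfonyl bromide, Cc1ccc(cc1)S(=O)(=O)Br
Why: Mukaiyama-type cobalt hydride hydrogen-atom-transfer hydrobromination: the hydrogen atom goes to the less hindered C8, and the C9 radical next to the quaternary C1 takes bromine from TsBr on the open equatorial side (the axial side is blocked by the syn-axial C4), giving the (9R) equatorial bromide cis to the lactone carbonyl.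

**Compound list**

1 | 2-methylbut-3-en-2-ol | CC(C)(O)C=C | starting material
2 | triethyl orthoacetate | CCOC(C)(OCC)OCC | starting material
3 | ethyl 5-methylhex-4-enoate | CCOC(=O)CCC=C(C)C | intermediate
4 | ethyl 3-[(2S)-3,3-dimethyloxiran-2-yl]propanoate | CCOC(=O)CC[C@@H]1OC1(C)C | intermediate
5 | ethyl (4R)-4-bromo-5-hydroxy-5-methylhexanoate | CCOC(=O)CC[C@@H](Br)C(C)(C)O | intermediate
6 | (5R)-5-bromo-6,6-dimethyloxan-2-one | CC1(C)OC(=O)CC[C@H]1Br | intermediate
7 | (3R)-3-bromo-2,2-dimethyl-6-methylideneoxane | CC1(C)OC(=C)CC[C@H]1Br | intermediate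
8 | (4R)-4-bromo-3,3-dimethylcyclohexan-1-one | CC1(C)CC(=O)CC[C@H]1Br | intermediate
9 | 2-methoxy-5-methylbenzoic acid | COc1ccc(C)cc1C(O)=O | starting material
10 | (2R)-2-(methoxymethyl)pyrrolidine | COC[C@H]1CCCN1 | starting material
11 | 2-methoxy-5-methylbenzoyl chloride | COc1ccc(C)cc1C(Cl)=O | intermediate
12 | (2-methoxy-5-methylphenyl)[(2R)-2-(methoxymethyl)pyrrolidin-1-yl]methanone | COC[C@H]1CCCN1C(=O)c1cc(C)ccc1OC | intermediate
13 | (4-bromobut-1-yn-1-yl)trimethylsilane | C[Si](C)(C)C#CCCBr | starting material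
14 | potassium amide enolate of the 1,4-dihydroarene (2-methoxy-5-methylcyclohexa-2,5-dien-1-ylidene enolate) | [K+].[O-]C(N1CCC[C@@H]1COC)=C1C=C(C)CC=C1OC | intermediate
15 | [(1S)-2-methoxy-5-methyl-1-(4-trimethylsilylbut-3-yn-1-yl)cyclohexa-2,5-dien-1-yl][(2R)-2-(methoxymethyl)pyrrolidin-1-yl]methanone | C[Si](C)(C)C#CCC[C@@]1(C(=O)N2CCC[C@@H]2COC)C(OC)=CCC(C)=C1 | intermediate
16 | [(1S)-1-(but-3-yn-1-yl)-2-methoxy-5-methylcyclohexa-2,5-dien-1-yl][(2R)-2-(methoxymethyl)pyrrolidin-1-yl]methanone | C#CCC[C@@]1(C(=O)N2CCC[C@@H]2COC)C(OC)=CCC(C)=C1 | intermediate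
17 | [(1S)-1-(but-3-yn-1-yl)-3-methyl-6-oxocyclohex-2-en-1-yl][(2R)-2-(methoxymethyl)pyrrolidin-1-yl]methanone | C#CCC[C@@]1(C(=O)N2CCC[C@@H]2COC)C(=O)CCC(C)=C1 | intermediate
18 | potassium enolate of 17 | [K+].C#CCC[C@@]1(C(=O)N2CCC[C@@H]2COC)C([O-])=CCC(C)=C1 | intermediate
19 | (6S)-6-(but-3-yn-1-yl)-6-{[(2R)-2-(methoxymethyl)pyrrolidin-1-yl]carbonyl}-4-methylcyclohexa-1,4-dien-1-yl trifluoromethanesulfonate | C#CCC[C@@]1(C(=O)N2CCC[C@@H]2COC)C(OS(=O)(=O)C(F)(F)F)=CCC(C)=C1 | intermediate
20 | lithium acetylide of 19 | [Li+].[C-]#CCC[C@@]1(C(=O)N2CCC[C@@H]2COC)C(OS(=O)(=O)C(F)(F)F)=CCC(C)=C1 | intermediate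
21 | (6S)-6-{4-[(1S,4R)-4-bromo-1-hydroxy-3,3-dimethylcyclohexyl]but-3-yn-1-yl}-6-{[(2R)-2-(methoxymethyl)pyrrolidin-1-yl]carbonyl}-4-methylcyclohexa-1,4-dien-1-yl trifluoromethanesulfonate | CC1(C)C[C@](O)(C#CCC[C@@]2(C(=O)N3CCC[C@@H]3COC)C(OS(=O)(=O)C(F)(F)F)=CCC(C)=C2)CC[C@H]1Br | intermediate
22 | cyclic iminium ether of 23 (C10=N+ of the (2R)-2-(methoxymethyl)pyrrolidinium unit in place of C10=O), acetate salt | CC1(C)C[C@](O)(/C=C2/CC[C@@]34C(=[N+]5CCC[C@@H]5COC)O[C@@](C)(CC=C3OS(=O)(=O)C(F)(F)F)[C@@H]24)CC[C@H]1Br.CC(=O)[O-] | intermediate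
23 | (1S,4Z,5S,6S)-4-{[(1S,4R)-4-bromo-1-hydroxy-3,3-dimethylcyclohexyl]methylidene}-6-methyl-10-oxo-11-oxatricyclo[4.3.2.0(1,5)]undec-8-en-9-yl trifluoromethanesulfonate | CC1(C)C[C@](O)(/C=C2/CC[C@@]34C(=O)O[C@@](C)(CC=C3OS(=O)(=O)C(F)(F)F)[C@@H]24)CC[C@H]1Br | intermediate
24 | (1S,4R,5S,6S)-4-{[(1R,4R)-4-bromo-1-hydroxy-3,3-dimethylcyclohexyl]methyl}-6-methyl-10-oxo-11-oxatricyclo[4.3.2.0(1,5)]undec-8-en-9-yl trifluoromethanesulfonate | CC1(C)C[C@](O)(C[C@H]2CC[C@@]34C(=O)O[C@@](C)(CC=C3OS(=O)(=O)C(F)(F)F)[C@@H]24)CC[C@H]1Br | intermediate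
25 | (1R,4R,5S,6S)-4-{[(1R,4R)-4-bromo-1-hydroxy-3,3-dimethylcyclohexyl]methyl}-6-methyl-11-oxatricyclo[4.3.2.0(1,5)]undec-8-en-10-one | CC1(C)C[C@](O)(C[C@H]2CC[C@@]34C(=O)O[C@@](C)(CC=C3)[C@@H]24)CC[C@H]1Br | intermediate
26 | (1R,4R,5S,6S,9R)-9-bromo-4-{[(1R,4R)-4-bromo-1-hydroxy-3,3-dimethylcyclohexyl]methyl}-6-methyl-11-oxatricyclo[4.3.2.0(1,5)]undecan-10-one | CC1(C)C[C@](O)(C[C@H]2CC[C@@]34C(=O)O[C@@](C)(CC[C@H]3Br)[C@@H]24)CC[C@H]1Br | target

**Step count**

Total steps: 13. Longest linear sequence: 10 (steps 1–5, then 9–13).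

**Three steps most likely to fail**

Step 5 (O-to-C ring switch). Risks are protonation of the enol ether, loss of HBr, or bromine transfer to the enol carbon instead of C–C closure. The fallback sets out from 6 and comes back at 8. Lactone 6 is opened with the lithium enolate of tert-butyl acetate (LiN(i-Pr)2, THF, −78 °C, cold AcOH quench) to tert-butyl (6R)-6-bromo-7-hydroxy-7-methyl-3-oxooctanoate F1. Its tertiary alcohol is ionised with SnCl4 (CH2Cl2, −78 to 0 °C), so that the β-keto ester carbon closes on the bromonium ion (White-type cyclisation of β-keto esters). This gives tert-butyl (5R)-5-bromo-6,6-dimethyl-2-oxocyclohexane-1-carboxylate F2. CF3CO2H, then gentle warming, removes the ester group and gives 8.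

Step 10 (gold carbolactonisation). Risks are 6-endo closure, Meyer–Schuster rearrangement of the propargylic alcohol, and catalyst inhibition by the released amine.

Step 13 (hydrobromination). Risks are hydrogen-atom transfer to C9 instead of C8 (bromine then ends on C8) and low reactivity of the hindered cis-alkene. The fallback sets out from 24 and comes back at 26. Miyaura borylation of the enol triflate (B2pin2, Pd(dppf)Cl2, KOAc, dioxane, 80 °C) gives the C9 alkenyl pinacol boronate F3. Hydrogenation (H2, [Ir(cod)(PCy3)(py)]PF6, CH2Cl2) adds hydrogen from the lactone face and gives the C9 alkyl pinacol boronate F4, with boron syn to C4. Boronate formation with 3,5-bis(trifluoromethyl)phenyllithium (one extra equivalent for the tertiary alcohol, THF, −78 °C) and NBS then replaces boron by bromine with inversion, giving the equatorial bromide 26.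

Further compounds

F1 | step 5 | tert-butyl (6R)-6-bromo-7-hydroxy-7-methyl-3-oxooctanoate | CC(C)(C)OC(=O)CC(=O)CC[C@@H](Br)C(C)(C)O
F2 | step 5 | tert-butyl (5R)-5-bromo-6,6-dimethyl-2-oxocyclohexane-1-carboxylate (C1 epimers) | CC(C)(C)OC(=O)C1C(=O)CC[C@@H](Br)C1(C)C
F3 | step 13 | C9 alkenyl pinacol boronate (24 with OTf replaced by Bpin) | CC1(C)C[C@](O)(C[C@H]2CC[C@@]34C(=O)O[C@@](C)(CC=C3B5OC(C)(C)C(C)(C)O5)[C@@H]24)CC[C@H]1Br
F4 | step 13 | C9 alkyl pinacol boronate (26 with Br replaced by Bpin of opposite configuration, boron syn to C4) | CC1(C)C[C@](O)(C[C@H]2CC[C@@]34C(=O)O[C@@](C)(CC[C@@H]3B5OC(C)(C)C(C)(C)O5)[C@@H]24)CC[C@H]1Br
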